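The eudesmane target is cut at C9 of ring B (C5–C6–C7–C8–C9–C10). Without this methylene, the C3 oxygen, the C4=C5 alkene with its methyl, quaternary C10 with its methyl and the C8 oxygen are those of a hydrindenedione available by amino-acid-catalysed aldol annulation. The key step inserts C9 between the C8 cyclopentanone carbonyl and the quaternary, allylic C10: dibromomethyllithium adds to C8 and the β-oxido carbenoid rearranges, so the five-membered ring becomes ring B in one operation with C10 unchanged. Its precursor is (5S,7aS)-5-silyloxy-4,7a-dimethylhexahydroinden-1-one. The C8 ketone of the product then serves for C7 alkylation and reduction to the 8β-alcohol.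

Key step: step 7

Remark: from compound 9 onward the text uses eudesmane numbering (ring A = C1–C5, C10; ring B = C5–C10; C8 = ketone carbon, C10 = quaternary carbon), β is the face of the C10 methyl, and LDA, LiTMP, n-BuLi and L-Selectride are taken as commercial solutions.

Step 1
Reactants: 1 2-methylcyclopentane-1,3-dione; 2 ethyl vinyl ketone
Product: 3 2-methyl-2-(3-oxopentyl)cyclopentane-1,3-dione
Conditions: H2O, AcOH (cat.), 70 °C
Reagents that add atoms: none
Why: Michael addition of the acidic 1,3-dione to the enone in water is the standard entry to the prochiral triketone; no stereocenter is formed.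

Step 2
Reactants: 3 2-methyl-2-(3-oxopentyl)cyclopentane-1,3-dione
Product: 5 (7aS)-4,7a-dimethyl-2,3,7,7a-tetrahydro-1H-indene-1,5(6H)-dione, via cis-fused ketol 4 (not isolated)
Conditions: L-phenylalanine, (+)-CSA, MeCN, reflux
Reagents that add atoms: none
Why: Hajos–Parrish–Eder–Sauer–Wiechert aldol condensation; the enamine of the side-chain ketone with the (S)-amino acid attacks one of the two enantiotopic ring carbonyls under carboxylic-acid direction and should set the quaternary centre as 7aS (C10 of the target), a primary amino acid being the usual choice for ethyl ketones; recrystallisation can raise the enantiomeric purity.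

Step 3
Reactants: 5 (7aS)-4,7a-dimethyl-2,3,7,7a-tetrahydro-1H-indene-1,5(6H)-dione
Product: 6 (7aS)-1,1-(ethylenedioxy)-4,7a-dimethyl-1,2,3,6,7,7a-hexahydro-5H-inden-5-one
Conditions: (TMSOCH2)2, TMSOTf (cat.), CH2Cl2, −78 → −20 °C
Reagents that add atoms: 1,2-bis(trimethylsilyloxy)ethane, C[Si](C)(C)OCCO[Si](C)(C)C
Why: Noyori dioxolanation under kinetic control should acetalise the saturated cyclopentanone and leave the tetrasubstituted, vinylogously deactivated enone, the same discrimination as between 17-keto and Δ4-3-keto groups of steroid diones.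

Step 4
Reactants: 6 (7aS)-1,1-(ethylenedioxy)-4,7a-dimethyl-1,2,3,6,7,7a-hexahydro-5H-inden-5-one
Product: 7 (5S,7aS)-1,1-(ethylenedioxy)-4,7a-dimethyl-2,3,5,6,7,7a-hexahydro-1H-inden-5-ol
Conditions: NaBH4, CeCl3·7H2O, MeOH, −20 °C
Reagents that add atoms: none
Why: Luche 1,2-reduction; hydride should enter pseudo-axially at C5 from the α face, anti to the angular methyl, to give the pseudo-equatorial 5β-alcohol (5S, C3 of the target), as in Δ4-3-keto steroids.

Step 5
Reactants: 7 (5S,7aS)-1,1-(ethylenedioxy)-4,7a-dimethyl-2,3,5,6,7,7a-hexahydro-1H-inden-5-ol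
Product: 8 (5S,7aS)-5-(tert-butyldimethylsilyloxy)-1,1-(ethylenedioxy)-4,7a-dimethyl-2,3,5,6,7,7a-hexahydro-1H-indene
Conditions: TBSCl, imidazole, DMF, rt
Reagents that add atoms: tert-butyldimethylsilyl chloride, CC(C)(C)[Si](C)(C)Cl
Why: Standard silylation of a secondary allylic alcohol with retention; the TBS ether tolerates the organolithium, enolate and hydride steps that follow.

Step 6
Reactants: 8 (5S,7aS)-5-(tert-butyldimethylsilyloxy)-1,1-(ethylenedioxy)-4,7a-dimethyl-2,3,5,6,7,7a-hexahydro-1H-indene
Product: 9 (5S,7aS)-5-(tert-butyldimethylsilyloxy)-4,7a-dimethyl-2,3,5,6,7,7a-hexahydro-1H-inden-1-one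
Conditions: PPTS (cat.), acetone/H2O, 50 °C
Reagents that add atoms: water, O
Why: Mild acid-catalysed acetal hydrolysis; a secondary TBS ether survives PPTS, and the freed ketone cannot move into conjugation with the C3a=C4 alkene because C7a is quaternary.

Step 7
Reactants: 9 (5S,7aS)-5-(tert-butyldimethylsilyloxy)-4,7a-dimethyl-2,3,5,6,7,7a-hexahydro-1H-inden-1-one; 10 dibromomethane
Product: 14 (3S,10R)-3-(tert-butyldimethylsilyloxy)-4,10-dimethyl-Δ4-octalin-8-one, via dibromomethyl carbinolate 11 (not isolated), via β-oxido carbenoid 12 (not isolated), via ring-expanded lithium enolate 13 (not isolated)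
Conditions: 10, LiTMP, THF, −78 °C; n-BuLi, −78 → 0 °C; AcOH
Reagents that add atoms: none
Why: Dibromomethyllithium, formed from 10 and LiTMP in the presence of the ketone, adds to the C8 carbonyl to give alkoxide 11; bromine–lithium exchange gives carbenoid 12, in which loss of bromide is concerted with a 1,2-shift of the C10–C8 bond onto the carbenoid carbon, and the resulting C8=C9 enolate 13 is protonated to 14. This is the known β-oxido carbenoid one-carbon homologation of cyclic ketones. Ring B is formed by ring enlargement, not by cyclisation: the cyclopentanone gains C9, with C8–C9 made in the addition and C9–C10 in the migration. No stereocenter is created, since the transient carbinol centre returns to a carbonyl, C10 migrates with retention so the centre from step 2 becomes 10R unchanged, and C3 is remote. The step needs migration of C10 in preference to the C7 methylene, which rests on the known preference of this rearrangement for the more substituted α-carbon, here quaternary and allylic. Enolisation of the ketone should be limited because the weakly basic reagent is generated and trapped at −78 °C.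

Step 8
Reactants: 14 (3S,10R)-3-(tert-butyldimethylsilyloxy)-4,10-dimethyl-Δ4-octalin-8-one; 15 methyl bromoacetate
Product: 18 methyl 2-[(3S,7R,10R)-3-(tert-butyldimethylsilyloxy)-4,10-dimethyl-8-oxo-Δ4-octalin-7-yl]acetate, via kinetic lithium enolate 16 (not isolated), via 7α-epimeric keto ester 17 (not isolated)
Conditions: LDA, THF, −78 °C; 15, DMPU, −78 → −20 °C; then NaOMe (cat.), MeOH, rt
Reagents that add atoms: none
Why: Kinetic enolate alkylation; LDA should deprotonate C7 because C9 is neopentyl (next to quaternary C10), axial attack from the α face should give mainly the 7α ester 17, and methoxide equilibration through the enolate moves the CH2CO2Me group to the equatorial 7β position (7R), any remaining 17 being separated and re-equilibrated.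

Step 9
Reactants: 18 methyl 2-[(3S,7R,10R)-3-(tert-butyldimethylsilyloxy)-4,10-dimethyl-8-oxo-Δ4-octalin-7-yl]acetate
Product: 20 (3S,7R,8R,10R)-3-(tert-butyldimethylsilyloxy)-13-noreudesm-4-en-12,8-olide, via lithium 8β-alkoxide 19 (not isolated)
Conditions: L-Selectride, THF, −78 → 0 °C; AcOH
Reagents that add atoms: none
Why: The bulky hydride should attack the C8 ketone equatorially from the α side, the axial β trajectory being blocked by the syn-axial C10 methyl, to give the axial 8β-alkoxide (8R); this is cis to the equatorial 7β side chain and closes the γ-lactone by intramolecular transesterification, while the methyl ester is inert to L-Selectride at low temperature.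

Step 10
Reactants: 20 (3S,7R,8R,10R)-3-(tert-butyldimethylsilyloxy)-13-noreudesm-4-en-12,8-olide
Product: 24 (3S,7R,8R,10R)-3-(tert-butyldimethylsilyloxy)eudesma-4,11(13)-dien-12,8-olide, via lactone lithium enolate 21 (not isolated), via Mannich base 22 (not isolated), via trimethylammonium iodide 23 (not isolated)
Conditions: LDA, THF, −78 °C; CH2=NMe2+ I−, −78 °C → rt; MeI, rt; aq. NaHCO3
Reagents that add atoms: Eschenmoser's salt (N,N-dimethylmethyleneiminium iodide), C=[N+](C)C.[I-]
Why: Standard α-methylenation of a γ-lactone: Mannich reaction of the lactone enolate with Eschenmoser's salt, N-methylation and E1cB loss of trimethylamine install the 11(13)-methylene; the C11 configuration of 22 is irrelevant and C7 and C8 are untouched.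

Step 11
Reactants: 24 (3S,7R,8R,10R)-3-(tert-butyldimethylsilyloxy)eudesma-4,11(13)-dien-12,8-olide
Product: 26 methyl (3S,7R,8R,10R)-3-(tert-butyldimethylsilyloxy)-8-hydroxyeudesma-4,11(13)-dien-12-oate, via lithium hydroxy carboxylate 25 (not isolated)
Conditions: LiOH (1.05 equiv), THF/H2O, 0 °C → rt; evaporate; MeI, DMF, rt
Reagents that add atoms: lithium hydroxide, [Li+].[OH-]; iodomethane, CI
Why: Saponification by acyl–oxygen cleavage keeps the C8–O bond (retention at C8), and O-alkylation of the carboxylate with iodomethane under non-acidic conditions gives the methyl ester without passing through the free hydroxy acid that would re-lactonise; the secondary alcohol is not methylated in the absence of strong base.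

Step 12
Reactants: 26 methyl (3S,7R,8R,10R)-3-(tert-butyldimethylsilyloxy)-8-hydroxyeudesma-4,11(13)-dien-12-oate
Product: 27 methyl (3S,7R,8R,10R)-8-acetoxy-3-(tert-butyldimethylsilyloxy)eudesma-4,11(13)-dien-12-oate
Conditions: Ac2O, Et3N, DMAP (cat.), CH2Cl2, 0 °C → rt
Reagents that add atoms: acetic anhydride, CC(=O)OC(C)=O
Why: DMAP-catalysed acylation of the axial 8β-alcohol with retention; capping it removes the only nucleophile able to re-close the lactone.

Step 13
Reactants: 27 methyl (3S,7R,8R,10R)-8-acetoxy-3-(tert-butyldimethylsilyloxy)eudesma-4,11(13)-dien-12-oate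
Product: 28 methyl (3S,7R,8R,10R)-8-acetoxy-3-hydroxyeudesma-4,11(13)-dien-12-oate
Conditions: HF·pyridine, pyridine/THF, 0 °C → rt
Reagents that add atoms: none
Why: Buffered fluoride desilylation cleaves only the Si–O bond, so the 3β-alcohol is freed with retention while acetate, acrylate ester and the allylic C–O bond remain.

Step 14
Reactants: 28 methyl (3S,7R,8R,10R)-8-acetoxy-3-hydroxyeudesma-4,11(13)-dien-12-oate
Product: 29 methyl (3S,7R,8R,10R)-8-acetoxy-3-(isobutyryloxy)eudesma-4,11(13)-dien-12-oate
Conditions: (i-PrCO)2O, Et3N, DMAP (cat.), CH2Cl2, rt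
Reagents that add atoms: isobutyric anhydride, CC(C)C(=O)OC(=O)C(C)C
Why: DMAP-catalysed esterification of the equatorial allylic 3β-alcohol proceeds at oxygen with retention and completes the target.

Compound list
1 | 2-methylcyclopentane-1,3-dione | CC1C(=O)CCC1=O | starting material
2 | ethyl vinyl ketone (pent-1-en-3-one) | CCC(=O)C=C | starting material
3 | 2-methyl-2-(3-oxopentyl)cyclopentane-1,3-dione (achiral) | CCC(=O)CCC1(C)C(=O)CCC1=O | intermediate
4 | (3aS,7aS)-3a-hydroxy-4,7a-dimethylhexahydro-1H-indene-1,5(4H)-dione, cis-fused ketol, C4 unassigned and lost on dehydration (formed in the flask) | C[C@]12CCC(=O)C(C)[C@@]1(O)CCC2=O | intermediate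
5 | (7aS)-4,7a-dimethyl-2,3,7,7a-tetrahydro-1H-indene-1,5(6H)-dione | C[C@]12CCC(=O)C(C)=C1CCC2=O | intermediate
6 | (7aS)-1,1-(ethylenedioxy)-4,7a-dimethyl-1,2,3,6,7,7a-hexahydro-5H-inden-5-one (C1 dioxolane of 5) | C[C@]12CCC(=O)C(C)=C1CCC23OCCO3 | intermediate
7 | (5S,7aS)-1,1-(ethylenedioxy)-4,7a-dimethyl-2,3,5,6,7,7a-hexahydro-1H-inden-5-ol (OH cis to the angular methyl) | C[C@]12CC[C@H](O)C(C)=C1CCC23OCCO3 | intermediate
8 | (5S,7aS)-5-(tert-butyldimethylsilyloxy)-1,1-(ethylenedioxy)-4,7a-dimethyl-2,3,5,6,7,7a-hexahydro-1H-indene | C[C@]12CC[C@H](O[Si](C)(C)C(C)(C)C)C(C)=C1CCC23OCCO3 | intermediate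
9 | (5S,7aS)-5-(tert-butyldimethylsilyloxy)-4,7a-dimethyl-2,3,5,6,7,7a-hexahydro-1H-inden-1-one (key-step precursor) | O=C1CCC2=C(C)[C@@H](O[Si](C)(C)C(C)(C)C)CC[C@]12C | intermediate
10 | dibromomethane | BrCBr | starting material
11 | lithium (1S,5S,7aS)-1-(dibromomethyl)-5-(tert-butyldimethylsilyloxy)-4,7a-dimethyl-2,3,5,6,7,7a-hexahydro-1H-inden-1-olate, carbinol configuration as expected for α-face addition and of no consequence (formed in the flask) | [Li]O[C@@]1(C(Br)Br)CCC2=C(C)[C@@H](O[Si](C)(C)C(C)(C)C)CC[C@]12C | intermediate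
12 | β-oxido carbenoid: the bromo(lithio)methyl analogue of 11, carbenoid carbon unassigned (formed in the flask) | [Li]O[C@@]1(C([Li])Br)CCC2=C(C)[C@@H](O[Si](C)(C)C(C)(C)C)CC[C@]12C | intermediate
13 | lithium C8=C9 enolate of 14 (formed in the flask) | C1CC2=C(C)[C@@H](O[Si](C)(C)C(C)(C)C)CC[C@]2(C)C=C1O[Li] | intermediate
14 | (3S,10R)-3-(tert-butyldimethylsilyloxy)-4,10-dimethyl-Δ4-octalin-8-one = (6S,8aR)-6-(tert-butyldimethylsilyloxy)-5,8a-dimethyl-3,4,6,7,8,8a-hexahydronaphthalen-2(1H)-one (key-step product) | C1CC2=C(C)[C@@H](O[Si](C)(C)C(C)(C)C)CC[C@]2(C)CC1=O | intermediate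
15 | methyl bromoacetate | COC(=O)CBr | starting material
16 | lithium C7=C8 enolate of 14 (formed in the flask) | [Li]OC1=CCC2=C(C)[C@@H](O[Si](C)(C)C(C)(C)C)CC[C@]2(C)C1 | intermediate
17 | methyl 2-[(3S,7S,10R)-3-(tert-butyldimethylsilyloxy)-4,10-dimethyl-8-oxo-Δ4-octalin-7-yl]acetate, 7α axial epimer (formed in the flask) | COC(=O)C[C@@H]1CC2=C(C)[C@@H](O[Si](C)(C)C(C)(C)C)CC[C@]2(C)CC1=O | intermediate
18 | methyl 2-[(3S,7R,10R)-3-(tert-butyldimethylsilyloxy)-4,10-dimethyl-8-oxo-Δ4-octalin-7-yl]acetate, 7β equatorial | COC(=O)C[C@H]1CC2=C(C)[C@@H](O[Si](C)(C)C(C)(C)C)CC[C@]2(C)CC1=O | intermediate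
19 | lithium 8β-alkoxide of the (3S,7R,8R,10R) hydroxy ester from 18 (formed in the flask) | COC(=O)C[C@H]1CC2=C(C)[C@@H](O[Si](C)(C)C(C)(C)C)CC[C@]2(C)C[C@H]1O[Li] | intermediate
20 | (3S,7R,8R,10R)-3-(tert-butyldimethylsilyloxy)-13-noreudesm-4-en-12,8-olide, cis-fused 8β,12-lactone with 7α-H and 8α-H | O=C1C[C@H]2CC3=C(C)[C@@H](O[Si](C)(C)C(C)(C)C)CC[C@]3(C)C[C@H]2O1 | intermediate
21 | lithium enolate of lactone 20 (formed in the flask) | [Li]OC1=C[C@H]2CC3=C(C)[C@@H](O[Si](C)(C)C(C)(C)C)CC[C@]3(C)C[C@H]2O1 | intermediate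
22 | 11-(dimethylaminomethyl) derivative of lactone 20, Mannich base, C11 unassigned (formed in the flask) | O=C1C(CN(C)C)[C@H]2CC3=C(C)[C@@H](O[Si](C)(C)C(C)(C)C)CC[C@]3(C)C[C@H]2O1 | intermediate
23 | trimethylammonium iodide from 22, C11 unassigned (formed in the flask) | O=C1C(C[N+](C)(C)C)[C@H]2CC3=C(C)[C@@H](O[Si](C)(C)C(C)(C)C)CC[C@]3(C)C[C@H]2O1.[I-] | intermediate
24 | (3S,7R,8R,10R)-3-(tert-butyldimethylsilyloxy)eudesma-4,11(13)-dien-12,8-olide | C=C1[C@H]2CC3=C(C)[C@@H](O[Si](C)(C)C(C)(C)C)CC[C@]3(C)C[C@H]2OC1=O | intermediate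
25 | lithium (3S,7R,8R,10R)-3-(tert-butyldimethylsilyloxy)-8-hydroxyeudesma-4,11(13)-dien-12-oate (formed in the flask) | C=C(C(=O)[O-])[C@H]1CC2=C(C)[C@@H](O[Si](C)(C)C(C)(C)C)CC[C@]2(C)C[C@H]1O.[Li+] | intermediate
26 | methyl (3S,7R,8R,10R)-3-(tert-butyldimethylsilyloxy)-8-hydroxyeudesma-4,11(13)-dien-12-oate | C=C(C(=O)OC)[C@H]1CC2=C(C)[C@@H](O[Si](C)(C)C(C)(C)C)CC[C@]2(C)C[C@H]1O | intermediate
27 | methyl (3S,7R,8R,10R)-8-acetoxy-3-(tert-butyldimethylsilyloxy)eudesma-4,11(13)-dien-12-oate | C=C(C(=O)OC)[C@H]1CC2=C(C)[C@@H](O[Si](C)(C)C(C)(C)C)CC[C@]2(C)C[C@H]1OC(C)=O | intermediate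
28 | methyl (3S,7R,8R,10R)-8-acetoxy-3-hydroxyeudesma-4,11(13)-dien-12-oate | C=C(C(=O)OC)[C@H]1CC2=C(C)[C@@H](O)CC[C@]2(C)C[C@H]1OC(C)=O | intermediate
29 | methyl (3S,7R,8R,10R)-8-acetoxy-3-(isobutyryloxy)eudesma-4,11(13)-dien-12-oate (3β-isobutyryloxy, 7β-acrylate, 8β-acetoxy, 10β-methyl) | C=C(C(=O)OC)[C@H]1CC2=C(C)[C@@H](OC(=O)C(C)C)CC[C@]2(C)C[C@H]1OC(C)=O | target

Total step count: 14. Longest linear sequence: 14 steps (1 and 2 to 29).

Steps most likely to fail

Step 7. The hindered cyclopentanone may be enolised instead of attacked, or the C7 methylene may migrate in competition with C10, which would place the carbonyl next to the quaternary carbon. The fallback starts from 9 and uses a cationic thio-semipinacol ring expansion, which forms the same two bonds by a different mechanism. Bis(phenylthio)methyllithium (from bis(phenylthio)methane and n-BuLi, THF, −78 °C) is added to the ketone to give the bis(phenylthio)methyl carbinol F1. Copper(I) triflate with Hünig's base in warm benzene removes one thiophenolate; the sulfur-stabilised cation draws over the more substituted, allylic C10 and gives the 9-phenylthio ketone F2. Samarium diiodide in THF/MeOH then cleaves the C–S bond and returns the route to 14.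

Step 8. Deprotonation may not be selective for C7, proton exchange between enolate and product may lead to over-alkylation, and the C7 equilibrium may be only moderately in favour of the 7β epimer. The fallback starts from 14 and builds the C7–C11 bond by a reversible crossed aldol condensation with glyoxylic acid (aq. NaOH, MeOH), which can only dehydrate at the unhindered C7 and should give the (E)-alkylidene keto acid F3. Zinc dust in AcOH/THF reduces the ene-1,4-dicarbonyl unit; protonation of the enol from the axial α direction places the side chain equatorial and gives the 7β keto acid F4. Esterification with MeI and K2CO3 in DMF returns the route to 18.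

Step 11. Hydroxide may add to the exocyclic methylene of the lactone, and the hydroxy ester may close back to the lactone while the carboxylate is being methylated. The fallback starts from Mannich base 22, isolated after the first half of step 10, so that the ring is opened before the Michael acceptor exists. LiOH in THF/H2O should give the lithium amino hydroxy carboxylate F5. Excess MeI in DMF esterifies the carboxylate and quaternises nitrogen in one operation to give the trimethylammonium iodide methyl ester F6. Aqueous NaHCO3 then eliminates trimethylamine and gives 26, where the route continues with the acetylation.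

Further compounds
F1 | step 7 | (1S,5S,7aS)-1-[bis(phenylthio)methyl]-5-(tert-butyldimethylsilyloxy)-4,7a-dimethyl-2,3,5,6,7,7a-hexahydro-1H-inden-1-ol | O[C@@]1(C(Sc3ccccc3)Sc3ccccc3)CCC2=C(C)[C@@H](O[Si](C)(C)C(C)(C)C)CC[C@]12C
F2 | step 7 | (3S,10S)-3-(tert-butyldimethylsilyloxy)-4,10-dimethyl-9-(phenylthio)-Δ4-octalin-8-one, C9 unassigned | C1CC2=C(C)[C@@H](O[Si](C)(C)C(C)(C)C)CC[C@]2(C)C(Sc3ccccc3)C1=O
F3 | step 8 | (E)-2-[(3S,10R)-3-(tert-butyldimethylsilyloxy)-4,10-dimethyl-8-oxo-Δ4-octalin-7-ylidene]acetic acid | OC(=O)/C=C1\CC2=C(C)[C@@H](O[Si](C)(C)C(C)(C)C)CC[C@]2(C)CC1=O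
F4 | step 8 | 2-[(3S,7R,10R)-3-(tert-butyldimethylsilyloxy)-4,10-dimethyl-8-oxo-Δ4-octalin-7-yl]acetic acid | OC(=O)C[C@H]1CC2=C(C)[C@@H](O[Si](C)(C)C(C)(C)C)CC[C@]2(C)CC1=O
F5 | step 11 | lithium (3S,7R,8R,10R)-3-(tert-butyldimethylsilyloxy)-13-(dimethylamino)-8-hydroxyeudesm-4-en-12-oate, C11 unassigned | CN(C)CC(C(=O)[O-])[C@H]1CC2=C(C)[C@@H](O[Si](C)(C)C(C)(C)C)CC[C@]2(C)C[C@H]1O.[Li+]
F6 | step 11 | methyl (3S,7R,8R,10R)-3-(tert-butyldimethylsilyloxy)-8-hydroxy-13-(trimethylammonio)eudesm-4-en-12-oate iodide, C11 unassigned | C[N+](C)(C)CC(C(=O)OC)[C@H]1CC2=C(C)[C@@H](O[Si](C)(C)C(C)(C)C)CC[C@]2(C)C[C@H]1O.[I-]
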